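## Analysis of the target

Numbering follows the eremophilane convention: ring A is C1, C2, C3, C4, C5, C10; ring B is C5 to C10; C11–C13 are the isopropenyl carbons; β is the face of the C5 methyl group.

- The target is a cis-fused decalin. Ring A holds the C2 ketone and the secondary C4 methyl group; ring B holds the C7 isopropenyl group, the C8 tiglate (E ester) and the C9 angelate (Z ester). The rings share the C5–C10 bond, and C5 is quaternary and methyl-substituted.
- The six stereocentres read 4β-methyl, 5β-methyl, 10β-H, 7β-isopropenyl, 8α-O and 9α-O. The two methyl groups are cis, the ring fusion is cis, the two ester oxygens are cis to each other, O8 is trans to the isopropenyl group and O9 is trans to H10.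
- In the chair–chair form that keeps the isopropenyl group and O8 equatorial, C4 is axial on ring B and O9 is axial on the concave α face beneath ring A. O9 can therefore only be created by delivering hydrogen to C9 from the convex face, and it is the harder oxygen to acylate.
- Sensitive elements are the angelate (Z to E isomerisation on heating with bases or nucleophiles), two unlike esters on a cis-diol (acyl migration while one hydroxyl is free), the isopropenyl group (migration into conjugation) and every β-oxygenated ketone met on the way (elimination).
- The difficulty is five contiguous stereocentres, C4–C5–C10–C9–C8, with C7 one carbon further, packed around a quaternary centre on a folded bicycle, plus the need to tell O8 from O9.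
- The strategy rests on one feature. C5–C10 and C6–C7 are the two σ-bonds a Diels–Alder reaction would form if C8=C9 were the new alkene, which is where the two oxygens sit. C5 with its methyl group and the neighbouring C4 are what an isopropenyl ketone leaves behind as dienophile when its carbonyl (later the C4 methyl) lies in the four-atom tether C1–C4 that becomes ring A.

## Retrosynthetic reasoning

**C2 carbonyl (28 ⇒ 27 ⇒ 26).** The ketone is traced to a silyl-protected 2β-carbinol. C2 is kept sp3 to the end because it steers the cycloaddition and anchors the ring A chair; with both esters in place the last oxidation has no selectivity problem.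

**C9–O acyl bond (26 ⇒ 23 + 24).** The angelate is cut before the tiglate because it is the more fragile ester. The forward step must acylate a hindered axial hydroxyl through mixed anhydride 25 without Z/E isomerisation; O8 is already esterified, so no regiochemical choice arises.

**C9–H bond (23 ⇒ 22).** The 9α-carbinol comes from the C9 ketone. Hydride can reach C9 only from the convex β face, which gives the concave alcohol that no addition to an alkene would deliver.

**C8–O bond (22 ⇒ 19 + 20, then 19 ⇒ 18).** The tiglate is cut at C8–O and not at O–acyl, so that the oxygen arrives as carboxylate 21 with inversion of an axial 8β-bromide. Bromide 19 comes from silyl enol ether 18, which fixes the site of functionalisation at C8 and not C10.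

**C7–C11 bond (18 ⇒ 16 + 17).** C7 is β to the C9 carbonyl, so the isopropenyl group is introduced by conjugate addition to enone 16, and the enolate is trapped on the C8 side.

**Allylic transposition (16 ⇒ 15 ⇒ 14 ⇒ 13).** The C9 carbonyl with a C7=C8 alkene is derived from a C8=C9 alkene by epoxidation, base-induced opening to the allylic alcohol and oxidation. This moves the alkene of the cycloadduct to where the carbon nucleophile is needed.

**C4 methyl (13 ⇒ 12 ⇒ 11).** The C4 methyl group is the former activating carbonyl: methylenation, then two hydrogen atoms added to C4=CH2 under conditions that favour the equatorial methyl group.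

**C5–C10 and C6–C7 (11 ⇒ 10).** Both rings, the quaternary centre and the ring fusion come from an intramolecular Diels–Alder reaction of trienone 10. The cut is made here because it removes two rings and two stereocentres at once and leaves a chain with a single stereocentre.

**C2–C3 bond (10 ⇒ 9 ⇒ 5 + 6).** The chain is one aldol bond between two achiral pieces, through enol borinate 7 and aldolate 8. This step sets C2 as S, the configuration that relays to 5β-methyl and 10β-H.

**Dienal (5 ⇒ 4 ⇒ 3 ⇒ 1).** The skipped dienal is made from ethyl sorbate by deconjugation through trienolate 2, reduction and mild reoxidation.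

## Alternatives that were turned down

**Alternative 1:** The C7–C8 bond of ring B is cut.
- Forward key step: a substrate with ring A complete, a prenyl chain on C5 and a PMB-protected α-oxygenated aldehyde arm (C9, C8) on C10 is closed by a Lewis-acid-promoted carbonyl-ene reaction of the citronellal-to-isopulegol kind (ZnBr2 or Me2AlCl). C7 attacks C8 while a methyl hydrogen moves to oxygen, giving A1, 8α-hydroxy-9α-(4-methoxybenzyloxy)-10βH-eremophil-11-en-2-one.
- For it: the C7–C8 bond, the isopropenyl group and the C8 hydroxyl appear in one step; the chair-like ene transition state normally places hydroxyl and isopropenyl trans; O8 (free) and O9 (ether) emerge already distinguished. On these points it is stronger than the chosen route, which tells the oxygens apart only by the order of their introduction.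
- Against it: the ene substrate must already hold C4, C5, C9 and C10 in the right relative and absolute sense, so the contiguous quaternary and tertiary centres still have to be built stepwise on a cyclohexanone. The α-alkoxy aldehyde can epimerise at C9, and the required chair has the C9 ether axial beside the reacting carbonyl, where a chelating Lewis acid may change the facial course.
- Comparison: the chosen strategy offers instead both rings, the quaternary centre and the ring fusion in one step from a chain made in five steps.

**Alternative 2:** C9–C10 and a sacrificial C1–C8 bond are cut.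
- Forward key step: a ring A enone (C1=C10 conjugated to the C2 carbonyl, C5 bearing the methyl group and a silyloxyethyl arm for C6 and C7) is irradiated with A3, 2,2-dimethyl-1,3-dioxole. This gives the cis-anti-cis cyclobutane A2; later retro-aldol cleavage of C1–C8 would leave a glycolaldehyde unit on C10.
- For it: enone–alkene photocycloaddition is dependable, the dioxole is symmetrical so there is no regiochemical issue, and both oxygens arrive together. On that point it is stronger than the chosen route.
- Against it: the face of addition depends on telling a methyl group from a two-carbon chain on the adjacent quaternary C5, which is a weak bias for the C10 configuration. The enone with its cis-dimethyl pattern must first be made enantioselectively. After fragmentation ring B still has to be closed at C7–C8 and the isopropenyl group added, through an epimerisable α-oxygenated aldehyde.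
- Comparison: it is longer and weaker at the ring fusion; the chosen strategy fixes the fusion in the same step that makes both rings.

**Alternative 3:** The C5–C6 bond is cut as the bond formed in a [3,3] shift.
- Forward key step: a masked ortho-quinone Diels–Alder reaction builds a bicyclo[2.2.2]octene frame whose C8 carbonyl takes up a dienyl nucleophile. The potassium alkoxide then undergoes anionic oxy-Cope rearrangement (C5–C6 forms, the C8–C3 bridge bond breaks), giving A4, the cis-fused 8-oxo-9,9-dimethoxy octalin with a C3=C4 alkene, a C2 PMB ether and the C7 isopropenyl group.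
- For it: the rearrangement is fast and stereospecific, the bicyclic frame enforces the cis fusion, the quaternary C5 is made in the shift, and C8 (ketone) and C9 (ketal) are in place and differentiated. C7 is α to the ketone and can be equilibrated. These are real advantages over the chosen route, where C7, C8 and C9 are won one at a time on a hindered bicycle.
- Against it: masked ortho-quinone cycloadditions give racemic bicycles unless a chiral partner or a resolution is added, and regio- and endo-control are needed for C1 and C2. Ring A still needs face-selective hydrogenation of C3=C4 for the cis-dimethyl pattern, and the concave 9α-oxygen still has to come from a late ketone reduction. The isopropenyl group β,γ to the C8 ketone can slide into conjugation.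
- Comparison: the length is similar; the chosen strategy offers absolute control from a single reagent-controlled aldol and commercial achiral inputs.

Key step: step 6

Remark on the chemistry: the (−)-antipode of Ipc2BCl is specified on the premise that methyl-ketone enol borinates of this reagent add to the Re face of the aldehyde; the (+)-reagent would be used if the sense proved opposite.

## Route

Step 1
Reactants: 1 ethyl (2E,4E)-hexa-2,4-dienoate (ethyl sorbate)
Product: 3 ethyl (3E)-hexa-3,5-dienoate, via lithium trienolate 2 (not isolated)
Conditions: LiN(i-Pr)2, DMPU, THF, −78 °C; then AcOH, −78 °C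
Reagents that add atoms: none
Why: Deconjugative protonation of an extended enolate: deprotonation at the terminal methyl group gives trienolate 2, which is protonated kinetically at the α-carbon, so the alkenes move out of conjugation and the new C3=C4 bond is E.

Step 2
Reactants: 3 ethyl (3E)-hexa-3,5-dienoate
Product: 4 (3E)-hexa-3,5-dien-1-ol
Conditions: LiAlH4, Et2O, 0 °C
Reagents that add atoms: none
Why: Hydride reduction of the ester; the unactivated diene is inert, and the alcohol is a stable storage form of the sensitive C6 unit.

Step 3
Reactants: 4 (3E)-hexa-3,5-dien-1-ol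
Product: 5 (3E)-hexa-3,5-dienal
Conditions: Dess–Martin periodinane, NaHCO3, CH2Cl2, 0 °C; cold filtered solution used at once
Reagents that add atoms: none
Why: Buffered periodinane oxidation is neutral and fast, so the β,γ-unsaturated aldehyde should form without migration of the alkene into conjugation.

Step 4
Reactants: 6 3-methylbut-3-en-2-one; 5 (3E)-hexa-3,5-dienal
Product: 9 (5S,7E)-5-hydroxy-2-methyldeca-1,7,9-trien-3-one, via enol borinate 7 (not isolated), via boron aldolate 8 (not isolated)
Conditions: 6, (−)-Ipc2BCl, Et3N, Et2O, 0 °C; then 5, −78 → −20 °C; then H2O2, MeOH, pH 7 buffer, 0 °C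
Reagents that add atoms: none
Why: Boron-mediated aldol addition of a methyl ketone: enol borinate 7 forms on the only enolisable side of 6 and adds to one aldehyde face through a cyclic six-membered transition state under control of the isopinocampheyl groups, and buffered peroxide cleaves aldolate 8. Such acetate-type boron aldols are usually selective but not completely so, so the optical purity is to be checked at this stage.

Step 5
Reactants: 9 (5S,7E)-5-hydroxy-2-methyldeca-1,7,9-trien-3-one
Product: 10 (5S,7E)-5-(tert-butyldimethylsilyloxy)-2-methyldeca-1,7,9-trien-3-one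
Conditions: TBSOTf, 2,6-lutidine, CH2Cl2, −78 °C
Reagents that add atoms: tert-butyldimethylsilyl trifluoromethanesulfonate, CC(C)(C)[Si](C)(C)OS(=O)(=O)C(F)(F)F
Why: Silylation with a silyl triflate and a hindered base at low temperature protects the β-hydroxy ketone without retro-aldol cleavage or elimination.

Step 6
Reactants: 10 (5S,7E)-5-(tert-butyldimethylsilyloxy)-2-methyldeca-1,7,9-trien-3-one
Product: 11 2β-(tert-butyldimethylsilyloxy)-5β-methyl-10βH-decal-8-en-4-one (cis-fused octalone)
Conditions: Et2AlCl (1.1 equiv), CH2Cl2, −78 → −20 °C
Reagents that add atoms: none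
Why: Complexation of the C4 carbonyl by Et2AlCl activates the s-cis isopropenyl ketone, and the terminal diene adds across C5=C6 in a concerted, asynchronous [4+2] in which the C6–C7 bond runs ahead of the C5–C10 bond. The closest known reaction type is the intramolecular Diels–Alder reaction of 1,7,9-decatrien-3-ones, which gives cis-fused octalones and is accelerated by alkylaluminium chlorides. Ring B is closed as the new cyclohexene by the cycloaddition itself (bonds C5–C10 and C6–C7), and ring A is closed by the C5–C10 bond through the four-atom tether C1–C4 in a chair-like six-membered array. The cis fusion (C5 methyl and H10 on one face) follows from the endo arrangement, in which the complexed tether carbonyl lies under C8–C9 of the diene and the α-methyl group points away. In that chair the E-diene is necessarily attached axially at C10, so the C2 silyloxy group can be equatorial only on the diene face that places it cis to H10; the other face would force it 1,3-diaxial to C9. C2 therefore fixes C10 and, through the suprafacial addition, C5, which is why the carbinol must be S. A boat-like tether, an option for trienones that lack the α-methyl group, is disfavoured here because it would press the C5 methyl group against C2. The step needs endo over exo closure and one diene face; the first is secured by the Lewis-acid-complexed carbonyl in the tether, the second by the equatorial preference of the silyl ether.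

Step 7
Reactants: 11 2β-(tert-butyldimethylsilyloxy)-5β-methyl-10βH-decal-8-en-4-one
Product: 12 2β-(tert-butyldimethylsilyloxy)-5β-methyl-4-methylene-10βH-decal-8-ene
Conditions: Cp2TiMe2, toluene, 70 °C
Reagents that add atoms: dimethyltitanocene, C[Ti](C)(C1C=CC=C1)C1C=CC=C1
Why: Petasis methylenation: the titanium methylidene formed on heating is non-basic, so the hindered, enolisable C4 ketone beside the quaternary centre is converted without β-elimination of the C2 silyl ether.

Step 8
Reactants: 12 2β-(tert-butyldimethylsilyloxy)-5β-methyl-4-methylene-10βH-decal-8-ene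
Product: 13 2β-(tert-butyldimethylsilyloxy)-4β,5β-dimethyl-10βH-decal-8-ene
Conditions: Mn(dpm)3 (cat.), PhSiH3, t-BuOOH, i-PrOH, 22 °C
Reagents that add atoms: none
Why: Hydrogen-atom-transfer hydrogenation with a metal hydride (dpm = dipivaloylmethanate): the 1,1-disubstituted alkene is selected over C8=C9 because only it gives a tertiary radical. That radical should accept the second hydrogen axially on the ring A chair that keeps the C2 silyloxy group equatorial; in this chair the C5 methyl group is axial, so the new equatorial C4 methyl group is cis to it (4β).

Step 9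
Reactants: 13 2β-(tert-butyldimethylsilyloxy)-4β,5β-dimethyl-10βH-decal-8-ene
Product: 14 8β,9β-epoxy-2β-(tert-butyldimethylsilyloxy)-4β,5β-dimethyl-10βH-decalin
Conditions: mCPBA, NaHCO3, CH2Cl2, 0 °C
Reagents that add atoms: 3-chloroperoxybenzoic acid, OOC(=O)c1cccc(Cl)c1
Why: Peracid epoxidation from the convex β face; on the α face C9 lies in the fold beneath ring A, under the axial hydrogens of C2 and C4.

Step 10
Reactants: 14 8β,9β-epoxy-2β-(tert-butyldimethylsilyloxy)-4β,5β-dimethyl-10βH-decalin
Product: 15 2β-(tert-butyldimethylsilyloxy)-4β,5β-dimethyl-10βH-decal-7-en-9β-ol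
Conditions: Et2AlCl, lithium 2,2,6,6-tetramethylpiperidide, toluene, 0 °C
Reagents that add atoms: none
Why: Base-induced isomerisation of an epoxide to an allylic alcohol by a bulky aluminium amide (syn elimination through a cyclic transition state): the amide should take the β-hydrogen of the unhindered C7 methylene and not the ring-fusion methine beside the quaternary centre, so the C8–O bond breaks and the alkene moves to C7=C8. A singlet-oxygen ene reaction was set aside for this transposition because the only well-aligned allylic hydrogen on the open face is H10, which would put the oxygen on C8; the carbinol configuration formed here is lost in step 11.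

Step 11
Reactants: 15 2β-(tert-butyldimethylsilyloxy)-4β,5β-dimethyl-10βH-decal-7-en-9β-ol
Product: 16 2β-(tert-butyldimethylsilyloxy)-4β,5β-dimethyl-10βH-decal-7-en-9-one
Conditions: Dess–Martin periodinane, NaHCO3, CH2Cl2, 0 °C → rt
Reagents that add atoms: none
Why: Neutral periodinane oxidation of the allylic alcohol gives the C9 enone without enolisation at the epimerisable ring-fusion carbon C10.

Step 12
Reactants: 16 2β-(tert-butyldimethylsilyloxy)-4β,5β-dimethyl-10βH-decal-7-en-9-one; 17 isopropenylmagnesium bromide
Product: 18 2β-(tert-butyldimethylsilyloxy)-9-(trimethylsilyloxy)-7αH,10βH-eremophila-8,11-diene (7β-isopropenyl silyl enol ether)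
Conditions: CuBr·SMe2 (20 mol %), Me3SiCl, THF, −78 °C; Et3N, then aqueous NaHCO3
Reagents that add atoms: chlorotrimethylsilane, C[Si](C)(C)Cl
Why: Copper-catalysed conjugate addition of a Grignard reagent, accelerated by Me3SiCl, which also traps the enolate regiospecifically as the C8=C9 silyl enol ether. The isopropenyl group should enter C7 from the convex β face, because the α face of ring B is covered by axial C4 and its inward hydrogen, and it ends equatorial.

Step 13
Reactants: 18 7β-isopropenyl silyl enol ether
Product: 19 8β-bromo-2β-(tert-butyldimethylsilyloxy)-7αH,10βH-eremophil-11-en-9-one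
Conditions: NBS, THF, −78 °C
Reagents that add atoms: N-bromosuccinimide, O=C1CCC(=O)N1Br
Why: Electrophilic bromination of a silyl enol ether, far faster than attack on the isopropenyl group: bromine adds to C8 along the axial direction on the open β face, the stereoelectronically preferred course, giving the axial 8β-bromo ketone.

Step 14
Reactants: 19 8β-bromo-2β-(tert-butyldimethylsilyloxy)-7αH,10βH-eremophil-11-en-9-one; 20 tiglic acid ((E)-2-methylbut-2-enoic acid)
Product: 22 2β-(tert-butyldimethylsilyloxy)-8α-tigloyloxy-7αH,10βH-eremophil-11-en-9-one, via caesium tiglate 21 (not isolated)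
Conditions: 20, Cs2CO3, DMF, 0 °C; then 19, 0 °C → rt
Reagents that add atoms: none
Why: SN2 displacement of an α-bromo ketone by a carboxylate: backside attack on the axial C8–Br bond inverts C8 to the equatorial 8α ester, which is also the more stable epimer, so enolisation under the mildly basic conditions cannot erode it. The weakly basic carboxylate should favour substitution over elimination toward C7.

Step 15
Reactants: 22 2β-(tert-butyldimethylsilyloxy)-8α-tigloyloxy-7αH,10βH-eremophil-11-en-9-one
Product: 23 2β-(tert-butyldimethylsilyloxy)-8α-tigloyloxy-7αH,10βH-eremophil-11-en-9α-ol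
Conditions: NaBH4, CeCl3·7H2O, MeOH/THF, −40 °C
Reagents that add atoms: none
Why: Luche-type ketone reduction: hydride can reach C9 only from the convex β face, since the α face points into the fold under ring A, so the 9α alcohol cis to O8 results. The cold, non-basic medium spares the tiglate, and migration of the acyl group from the open equatorial O8 to the buried O9 is uphill.

Step 16
Reactants: 23 2β-(tert-butyldimethylsilyloxy)-8α-tigloyloxy-7αH,10βH-eremophil-11-en-9α-ol; 24 angelic acid ((Z)-2-methylbut-2-enoic acid)
Product: 26 9α-angeloyloxy-2β-(tert-butyldimethylsilyloxy)-8α-tigloyloxy-7αH,10βH-eremophil-11-ene, via mixed anhydride 25 (not isolated)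
Conditions: 24, 2,4,6-trichlorobenzoyl chloride, Et3N, toluene, rt; then 23, 80 °C
Reagents that add atoms: none
Why: Yamaguchi-type esterification through mixed anhydride 25: the activated angeloyl group is transferred to the hindered axial C9 hydroxyl on heating without a nucleophilic catalyst, conditions chosen to keep the Z geometry. O8 is already acylated, so no regiochemical choice exists.

Step 17
Reactants: 26 9α-angeloyloxy-2β-(tert-butyldimethylsilyloxy)-8α-tigloyloxy-7αH,10βH-eremophil-11-ene
Product: 27 9α-angeloyloxy-8α-tigloyloxy-7αH,10βH-eremophil-11-en-2β-ol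
Conditions: HF·pyridine, pyridine, THF, 0 °C → rt
Reagents that add atoms: none
Why: Fluoride cleavage of the secondary silyl ether under buffered, weakly acidic conditions that leave both unsaturated esters and the isopropenyl group untouched.

Step 18
Reactants: 27 9α-angeloyloxy-8α-tigloyloxy-7αH,10βH-eremophil-11-en-2β-ol
Product: 28 9α-angeloyloxy-8α-tigloyloxy-7αH,10βH-eremophil-11-en-2-one (target)
Conditions: Dess–Martin periodinane, NaHCO3, CH2Cl2, 0 °C
Reagents that add atoms: none
Why: Neutral periodinane oxidation of the only free hydroxyl, which is equatorial and unhindered, gives the C2 ketone and removes the stereocentre that steered the cycloaddition. No position α or β to the new ketone carries a leaving group.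

## Compound list

1 | ethyl (2E,4E)-hexa-2,4-dienoate (ethyl sorbate) | CCOC(=O)/C=C/C=C/C | starting material
2 | lithium (3E)-1-ethoxyhexa-1,3,5-trien-1-olate (trienolate of 1) | CCOC(O[Li])=C/C=C/C=C | intermediate
3 | ethyl (3E)-hexa-3,5-dienoate | CCOC(=O)C/C=C/C=C | intermediate
4 | (3E)-hexa-3,5-dien-1-ol | OCC/C=C/C=C | intermediate
5 | (3E)-hexa-3,5-dienal | O=CC/C=C/C=C | intermediate
6 | 3-methylbut-3-en-2-one | CC(=O)C(C)=C | starting material
7 | 3-methylbuta-1,3-dien-2-yl diisopinocampheylborinate (enol borinate from 6 and (−)-Ipc2BCl) | C=C(C)C(=C)OB([C@H]1[C@H](C)[C@H]2C[C@@H](C1)C2(C)C)[C@H]1[C@H](C)[C@H]2C[C@@H](C1)C2(C)C | intermediate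
8 | diisopinocampheylboron aldolate of 9 | C=C(C)C(=O)C[C@@H](OB([C@H]1[C@H](C)[C@H]2C[C@@H](C1)C2(C)C)[C@H]1[C@H](C)[C@H]2C[C@@H](C1)C2(C)C)C/C=C/C=C | intermediate
9 | (5S,7E)-5-hydroxy-2-methyldeca-1,7,9-trien-3-one | C=C(C)C(=O)C[C@@H](O)C/C=C/C=C | intermediate
10 | (5S,7E)-5-(tert-butyldimethylsilyloxy)-2-methyldeca-1,7,9-trien-3-one | C=C(C)C(=O)C[C@@H](O[Si](C)(C)C(C)(C)C)C/C=C/C=C | intermediate
11 | 2β-(tert-butyldimethylsilyloxy)-5β-methyl-10βH-decal-8-en-4-one | O=C1C[C@@H](O[Si](C)(C)C(C)(C)C)C[C@@H]2C=CCC[C@]12C | intermediate
12 | 2β-(tert-butyldimethylsilyloxy)-5β-methyl-4-methylene-10βH-decal-8-ene | C=C1C[C@@H](O[Si](C)(C)C(C)(C)C)C[C@@H]2C=CCC[C@]12C | intermediate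
13 | 2β-(tert-butyldimethylsilyloxy)-4β,5β-dimethyl-10βH-decal-8-ene | C[C@H]1C[C@@H](O[Si](C)(C)C(C)(C)C)C[C@@H]2C=CCC[C@]12C | intermediate
14 | 8β,9β-epoxy-2β-(tert-butyldimethylsilyloxy)-4β,5β-dimethyl-10βH-decalin | C[C@H]1C[C@@H](O[Si](C)(C)C(C)(C)C)C[C@@H]2[C@H]3O[C@H]3CC[C@]12C | intermediate
15 | 2β-(tert-butyldimethylsilyloxy)-4β,5β-dimethyl-10βH-decal-7-en-9β-ol | C[C@H]1C[C@@H](O[Si](C)(C)C(C)(C)C)C[C@@H]2[C@@H](O)C=CC[C@]12C | intermediate
16 | 2β-(tert-butyldimethylsilyloxy)-4β,5β-dimethyl-10βH-decal-7-en-9-one | C[C@H]1C[C@@H](O[Si](C)(C)C(C)(C)C)C[C@@H]2C(=O)C=CC[C@]12C | intermediate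
17 | isopropenylmagnesium bromide | C=C(C)[Mg]Br | starting material
18 | 2β-(tert-butyldimethylsilyloxy)-9-(trimethylsilyloxy)-7αH,10βH-eremophila-8,11-diene | C[C@H]1C[C@@H](O[Si](C)(C)C(C)(C)C)C[C@@H]2C(O[Si](C)(C)C)=C[C@@H](C(C)=C)C[C@]12C | intermediate
19 | 8β-bromo-2β-(tert-butyldimethylsilyloxy)-7αH,10βH-eremophil-11-en-9-one | C[C@H]1C[C@@H](O[Si](C)(C)C(C)(C)C)C[C@@H]2C(=O)[C@@H](Br)[C@@H](C(C)=C)C[C@]12C | intermediate
20 | tiglic acid ((E)-2-methylbut-2-enoic acid) | OC(=O)/C(C)=C/C | starting material
21 | caesium tiglate | [Cs+].[O-]C(=O)/C(C)=C/C | intermediate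
22 | 2β-(tert-butyldimethylsilyloxy)-8α-tigloyloxy-7αH,10βH-eremophil-11-en-9-one | C[C@H]1C[C@@H](O[Si](C)(C)C(C)(C)C)C[C@@H]2C(=O)[C@H](OC(=O)/C(C)=C/C)[C@@H](C(C)=C)C[C@]12C | intermediate
23 | 2β-(tert-butyldimethylsilyloxy)-8α-tigloyloxy-7αH,10βH-eremophil-11-en-9α-ol | C[C@H]1C[C@@H](O[Si](C)(C)C(C)(C)C)C[C@@H]2[C@H](O)[C@H](OC(=O)/C(C)=C/C)[C@@H](C(C)=C)C[C@]12C | intermediate
24 | angelic acid ((Z)-2-methylbut-2-enoic acid) | OC(=O)/C(C)=C\C | starting material
25 | angelic 2,4,6-trichlorobenzoic anhydride | C\C=C(C)/C(=O)OC(=O)c1c(Cl)cc(Cl)cc1Cl | intermediate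
26 | 9α-angeloyloxy-2β-(tert-butyldimethylsilyloxy)-8α-tigloyloxy-7αH,10βH-eremophil-11-ene | C[C@H]1C[C@@H](O[Si](C)(C)C(C)(C)C)C[C@@H]2[C@H](OC(=O)/C(C)=C\C)[C@H](OC(=O)/C(C)=C/C)[C@@H](C(C)=C)C[C@]12C | intermediate
27 | 9α-angeloyloxy-8α-tigloyloxy-7αH,10βH-eremophil-11-en-2β-ol | C[C@H]1C[C@@H](O)C[C@@H]2[C@H](OC(=O)/C(C)=C\C)[C@H](OC(=O)/C(C)=C/C)[C@@H](C(C)=C)C[C@]12C | intermediate
28 | 9α-angeloyloxy-8α-tigloyloxy-7αH,10βH-eremophil-11-en-2-one | C=C(C)[C@H]1C[C@@]2(C)[C@H](CC(=O)C[C@@H]2C)[C@H](OC(=O)/C(C)=C\C)[C@@H]1OC(=O)/C(C)=C/C | target

## Step count and least certain steps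

Total: 18 steps. Longest linear sequence: 18 steps, from 1 to 28; compounds 6, 17, 20 and 24 are commercial and enter directly.

**Step 6 (key step).**
- What may go wrong: erosion of the endo preference, leading to exo closure and a trans ring fusion, because an α-methyl dienophile has a weaker endo bias; a weaker relay from C2 if the tether departs from the chair; Lewis-acid-induced loss of the β-silyloxy group or oligomerisation of the diene.
- Fallback: a different control element. Free aldol 9 is treated with Me2AlCl (2 equiv, CH2Cl2, −78 → 0 °C); the aluminium alkoxide binds the C4 carbonyl in a six-membered chelate, which activates the dienophile from within and holds O2 equatorial on the forming ring A. Cyclisation should give the hydroxy octalone F1, and TBSOTf/2,6-lutidine returns to 11.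
- Because C2 is oxidised at the end, a relay of the opposite sense would simply call for the other antipode of the borane in step 4.

**Step 4.**
- What may go wrong: incomplete enantioselection in the reagent-controlled aldol, which would carry through the whole route.
- Fallback from 5: an auxiliary-controlled acetate aldol with N-acetyl-(S)-4-isopropyl-1,3-thiazolidine-2-thione (Sn(OTf)2, N-ethylpiperidine, CH2Cl2, −78 °C) gives the adduct F2. Its diastereomers are separable, so optical purity no longer rests on reagent control; the S auxiliary is expected to give the 3S carbinol through the tin-chelated transition state, and the antipode is available otherwise.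
- Silylation gives the silyl ether F3, MeNHOMe·HCl with imidazole gives the Weinreb amide F4, and isopropenylmagnesium bromide 17 (THF, −78 → 0 °C) gives 10.

**Step 8.**
- What may go wrong: poor facial selectivity at C4. The axial approach on the α face is flanked by C9, and the chair preference is worth only one equatorial silyloxy group. Partial reduction of C8=C9 is a second possibility.
- Fallback from 11: deliver the methyl carbon from the β-hydroxyl. KN(SiMe3)2 and PhNTf2 give the enol triflate F5; Pd(OAc)2, PPh3, HCO2H and n-Bu3N give the diene F6; n-Bu4NF gives the allylic alcohol F7.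
- Hydroxyl-directed Simmons–Smith cyclopropanation (Et2Zn, CH2I2) puts the methylene on the β face and gives the cyclopropyl carbinol F8. Periodinane oxidation gives the cyclopropyl ketone F9.
- Li in NH3 with t-BuOH cleaves the cyclopropane bond that overlaps with the carbonyl and reduces the ketone to the equatorial alcohol F10, which now carries the 4β-methyl group. TBSOTf/2,6-lutidine returns to 13.

**Step 10.**
- What may go wrong: proton removal at the ring-fusion carbon C10 instead of C7, since the β-hydrogen at C10 is the better aligned one. This would move the alkene to C9=C10 and leave the oxygen on C8.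
- Fallback from 14: nucleophilic opening in place of deprotonation. Sodium benzeneselenolate (from PhSeSePh and NaBH4, EtOH, reflux) should attack C8 from the open side, because the backside of C9 points into the fold under ring A, giving the hydroxy selenide F11.
- H2O2 (THF, 0 °C → rt) then eliminates the selenoxide, which can only go toward C7, and returns to 15.

**Step 12.**
- What may go wrong: poor facial selectivity at C7. The stereoelectronically preferred axial trajectory on the locked half-chair is the α one, syn to C4, and it may compete with the convex approach. Addition to the carbonyl is a minor risk.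
- Fallback from 16: make C7 epimerisable. Lithium bis(1-ethoxyvinyl)cuprate (from ethyl vinyl ether, t-BuLi and CuI) adds to give the ethoxyvinyl ketone F12.
- Dilute aqueous HCl and then DBU at room temperature give the acetyl diketone F13 as the equatorial 7β epimer, since C7 is now α to a carbonyl and the axial epimer suffers a 1,3-diaxial clash with C4.
- Ph3P=CH2 (1 equiv, THF, −78 → 0 °C) methylenates the unhindered methyl ketone to the isopropenyl ketone F14, and LiN(i-Pr)2 with Me3SiCl (kinetic enolisation at the C8 methylene) returns to 18.

**Step 16.**
- What may go wrong: slow acylation of the buried axial C9 hydroxyl, with Z to E isomerisation of the angeloyl donor on prolonged heating.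
- Fallback from 23: build the angelate on the molecule. 2-[Bis(2,2,2-trifluoroethoxy)phosphoryl]propanoic acid with dicyclohexylcarbodiimide and catalytic 4-(dimethylamino)pyridine acylates through a small, ketene-like species and gives the phosphonate ester F15.
- Still–Gennari olefination (KN(SiMe3)2, 18-crown-6, THF, −78 °C, then acetaldehyde) forms the Z alkene and returns to 26.

## Further compounds

F1 | step 6 | 2β-hydroxy-5β-methyl-10βH-decal-8-en-4-one | O=C1C[C@@H](O)C[C@@H]2C=CCC[C@]12C
F2 | step 4 | (S)-3-[(3S,5E)-3-hydroxyocta-5,7-dienoyl]-4-isopropyl-1,3-thiazolidine-2-thione | CC(C)[C@H]1CSC(=S)N1C(=O)C[C@@H](O)C/C=C/C=C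
F3 | step 4 | (S)-3-[(3S,5E)-3-(tert-butyldimethylsilyloxy)octa-5,7-dienoyl]-4-isopropyl-1,3-thiazolidine-2-thione | CC(C)[C@H]1CSC(=S)N1C(=O)C[C@@H](O[Si](C)(C)C(C)(C)C)C/C=C/C=C
F4 | step 4 | (3S,5E)-3-(tert-butyldimethylsilyloxy)-N-methoxy-N-methylocta-5,7-dienamide | CON(C)C(=O)C[C@@H](O[Si](C)(C)C(C)(C)C)C/C=C/C=C
F5 | step 8 | 2β-(tert-butyldimethylsilyloxy)-5β-methyl-10βH-decala-3,8-dien-4-yl trifluoromethanesulfonate | O=S(=O)(OC1=C[C@@H](O[Si](C)(C)C(C)(C)C)C[C@@H]2C=CCC[C@]12C)C(F)(F)F
F6 | step 8 | 2β-(tert-butyldimethylsilyloxy)-5β-methyl-10βH-decala-3,8-diene | C1=C[C@@H](O[Si](C)(C)C(C)(C)C)C[C@@H]2C=CCC[C@]12C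
F7 | step 8 | 5β-methyl-10βH-decala-3,8-dien-2β-ol | C1=C[C@@H](O)C[C@@H]2C=CCC[C@]12C
F8 | step 8 | 3β,4β-methano-5β-methyl-10βH-decal-8-en-2β-ol | O[C@H]1C[C@@H]2C=CCC[C@]2(C)[C@H]3C[C@@H]13
F9 | step 8 | 3β,4β-methano-5β-methyl-10βH-decal-8-en-2-one | O=C1C[C@@H]2C=CCC[C@]2(C)[C@H]3C[C@@H]13
F10 | step 8 | 4β,5β-dimethyl-10βH-decal-8-en-2β-ol | C[C@H]1C[C@@H](O)C[C@@H]2C=CCC[C@]12C
F11 | step 10 | 2β-(tert-butyldimethylsilyloxy)-4β,5β-dimethyl-8α-(phenylselanyl)-10βH-decalin-9β-ol | C[C@H]1C[C@@H](O[Si](C)(C)C(C)(C)C)C[C@@H]2[C@@H](O)[C@H]([Se]c3ccccc3)CC[C@]12C
F12 | step 12 | 2β-(tert-butyldimethylsilyloxy)-7-(1-ethoxyvinyl)-4β,5β-dimethyl-10βH-decalin-9-one (C7 epimers) | C[C@H]1C[C@@H](O[Si](C)(C)C(C)(C)C)C[C@@H]2C(=O)CC(C(=C)OCC)C[C@]12C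
F13 | step 12 | 7β-acetyl-2β-(tert-butyldimethylsilyloxy)-4β,5β-dimethyl-10βH-decalin-9-one | C[C@H]1C[C@@H](O[Si](C)(C)C(C)(C)C)C[C@@H]2C(=O)C[C@@H](C(C)=O)C[C@]12C
F14 | step 12 | 2β-(tert-butyldimethylsilyloxy)-7αH,10βH-eremophil-11-en-9-one | C[C@H]1C[C@@H](O[Si](C)(C)C(C)(C)C)C[C@@H]2C(=O)C[C@@H](C(C)=C)C[C@]12C
F15 | step 16 | 9α-{2-[bis(2,2,2-trifluoroethoxy)phosphoryl]propanoyloxy}-2β-(tert-butyldimethylsilyloxy)-8α-tigloyloxy-7αH,10βH-eremophil-11-ene | C[C@H]1C[C@@H](O[Si](C)(C)C(C)(C)C)C[C@@H]2[C@H](OC(=O)C(C)P(=O)(OCC(F)(F)F)OCC(F)(F)F)[C@H](OC(=O)/C(C)=C/C)[C@@H](C(C)=C)C[C@]12C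
A1 | alternative 1 | 8α-hydroxy-9α-(4-methoxybenzyloxy)-7αH,10βH-eremophil-11-en-2-one | C=C(C)[C@H]1C[C@@]2(C)[C@H](CC(=O)C[C@@H]2C)[C@H](OCc3ccc(OC)cc3)[C@@H]1O
A2 | alternative 2 | cis-anti-cis cyclobutane photoadduct with the acetonide on C8 and C9 | CC(C)(C)[Si](C)(C)OCC[C@@]1(C)[C@H]2[C@@H]3OC(C)(C)O[C@@H]3[C@H]2C(=O)C[C@@H]1C
A3 | alternative 2 | 2,2-dimethyl-1,3-dioxole | CC1(C)OC=CO1
A4 | alternative 3 | cis-fused 9,9-dimethoxy-8-oxo octalin with C3=C4 alkene, C2 PMB ether and C7 isopropenyl group | C=C(C)[C@H]1C[C@@]2(C)[C@H](C[C@H](OCc3ccc(OC)cc3)C=C2C)C(OC)(OC)C1=O
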